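Germacrane numbering (C1–C15) is used throughout. Everything rests on opening the ten-membered ring between C7, the β-carbon of the butenolide ring, and C8, the carbinol carbon that bears the methacrylate: an alkenyl-metal/aldehyde retron. An intramolecular Nozaki–Hiyama–Kishi addition of a C7 iodide to a C8 aldehyde closes the carbocycle and sets C8 in one operation. The open-chain precursor is a 4-iodobutenolide carrying C2 and C6: C2 and the E-C4=C5 olefin come from a catalytic asymmetric vinylogous Mukaiyama aldol reaction, C6 and the C7 iodide from an asymmetric alkynylation relayed through an allenoate (anti-SN2' carbonylation, then iodolactonisation).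

Key step: step 16

Remark: where a chiral catalyst is named, the enantiomer meant is the one that gives the facial sense stated in that step; if the sense proves to be the reverse, its antipode is used.

Step 1
Reactants: 1 tert-butyl(but-3-yn-1-yloxy)dimethylsilane
Product: 4 (E)-5-[(tert-butyldimethylsilyl)oxy]-3-methylpent-2-en-1-ol, via alkenyldimethylalane 2 (not isolated), via lithium alkenylalanate 3 (not isolated)
Conditions: Me3Al (2.5 equiv), Cp2ZrCl2 (0.25 equiv), CH2Cl2, 0 °C → rt; n-BuLi, −78 °C; (CH2O)n, THF, −78 °C → rt; Rochelle salt work-up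
Reagents that add atoms: trimethylaluminium C[Al](C)C; paraformaldehyde (as formaldehyde) C=O
Why: Negishi carboalumination adds methyl and aluminium syn across the alkyne with the metal on the terminal carbon, and formaldehyde traps the ate complex with retention, which fixes the E geometry of C1=C10.

Step 2
Reactants: 4 allylic alcohol
Product: 5 (E)-5-[(tert-butyldimethylsilyl)oxy]-3-methylpent-2-enal
Conditions: MnO2 (20 equiv), CH2Cl2, rt
Reagents that add atoms: none
Why: MnO2 oxidises the allylic alcohol selectively and should not isomerise the olefin (allylic oxidation).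

Step 3
Reactants: 6 ethyl 3-methylbut-2-enoate
Product: 8 tert-butyl[(1-ethoxy-3-methylbuta-1,3-dien-1-yl)oxy]dimethylsilane, via lithium dienolate 7 (not isolated)
Conditions: LiN(i-Pr)2, THF, −78 °C; then TBSCl, DMPU, −78 °C → rt
Reagents that add atoms: tert-butylchlorodimethylsilane CC(C)(C)[Si](C)(C)Cl
Why: Kinetic γ-deprotonation of the enoate and O-silylation of the dienolate give the vinylogous silyl ketene acetal, whose acetal geometry is immaterial for the next step.

Step 4
Reactants: 5 enal; 8 silyl dienolate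
Product: 9 ethyl (2E,5R,6E)-9-[(tert-butyldimethylsilyl)oxy]-5-hydroxy-3,7-dimethylnona-2,6-dienoate
Conditions: SiCl4 (1.2 equiv), (R,R)-binaphthyldiamine-derived bisphosphoramide (5 mol %), i-Pr2NEt (0.1 equiv), CH2Cl2, −78 °C; aq NaHCO3/KF
Reagents that add atoms: none
Why: SiCl4 activated by the chiral Lewis base promotes a vinylogous Mukaiyama aldol reaction in which the dienolate attacks only through its γ-carbon on the Re face of the enal, setting C2 as R, while the s-trans dienolate should deliver the E-configured C4=C5 enoate.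

Step 5
Reactants: 9 hydroxy ester
Product: 10 ethyl (2E,5R,6E)-9-[(tert-butyldimethylsilyl)oxy]-3,7-dimethyl-5-[(triethylsilyl)oxy]nona-2,6-dienoate
Conditions: TESCl, imidazole, DMF, 0 °C
Reagents that add atoms: chlorotriethylsilane CC[Si](CC)(CC)Cl
Why: Silylation masks the C2 hydroxyl against the hydride, oxidation and palladium steps, and the triethylsilyl ether can later be removed beside the primary TBS ether.

Step 6
Reactants: 10 silyl-protected ester
Product: 11 (2E,5R,6E)-9-[(tert-butyldimethylsilyl)oxy]-3,7-dimethyl-5-[(triethylsilyl)oxy]nona-2,6-dien-1-ol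
Conditions: i-Bu2AlH (2.2 equiv), CH2Cl2, −78 °C; Rochelle salt work-up
Reagents that add atoms: none
Why: i-Bu2AlH reduces the conjugated ester in the 1,2-sense to the allylic alcohol at low temperature and leaves both silyl ethers untouched.

Step 7
Reactants: 11 allylic alcohol
Product: 12 (2E,5R,6E)-9-[(tert-butyldimethylsilyl)oxy]-3,7-dimethyl-5-[(triethylsilyl)oxy]nona-2,6-dienal
Conditions: MnO2 (20 equiv), CH2Cl2, rt
Reagents that add atoms: none
Why: Selective allylic oxidation with MnO2 gives the C6 enal with the E-C4=C5 geometry retained.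

Step 8
Reactants: 13 prop-2-yn-1-ol
Product: 14 triethyl(prop-2-yn-1-yloxy)silane
Conditions: TESCl, imidazole, CH2Cl2, 0 °C
Reagents that add atoms: chlorotriethylsilane CC[Si](CC)(CC)Cl
Why: Standard silylation; the silyl ether at the future C13 is inert to the zinc and palladium steps and, unlike an ester, is not a leaving group next to the later allene.

Step 9
Reactants: 12 enal; 14 alkyne
Product: 16 (4S,5E,8R,9E)-12-[(tert-butyldimethylsilyl)oxy]-6,10-dimethyl-1,8-bis[(triethylsilyl)oxy]dodeca-5,9-dien-2-yn-4-ol, via methylzinc alkynylide 15 (not isolated)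
Conditions: 14 (3 equiv), Me2Zn (3 equiv), (R,R)-ProPhenol (20 mol %), Ph3PO (40 mol %), toluene, 0 °C; then 12, 4 °C
Reagents that add atoms: none
Why: Zinc–ProPhenol-catalysed alkynylation, for which enals are favoured acceptors, delivers the alkynyl group to the Re face of the C6 aldehyde under catalyst control and sets the carbinol as S, the remote C2 centre having no say.

Step 10
Reactants: 16 propargylic alcohol
Product: 17 (4S,5E,8R,9E)-12-[(tert-butyldimethylsilyl)oxy]-6,10-dimethyl-1,8-bis[(triethylsilyl)oxy]dodeca-5,9-dien-2-yn-4-yl methyl carbonate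
Conditions: ClCO2Me, pyridine, DMAP (cat.), CH2Cl2, 0 °C
Reagents that add atoms: methyl chloroformate COC(=O)Cl
Why: Acylation gives a carbonate that can be isolated yet ionises readily with zerovalent palladium, whereas a sulfonate of this doubly activated alcohol would solvolyse.

Step 11
Reactants: 17 propargylic carbonate
Product: 18 methyl (aR,5E,8R,9E)-12-[(tert-butyldimethylsilyl)oxy]-6,10-dimethyl-8-[(triethylsilyl)oxy]-2-{[(triethylsilyl)oxy]methyl}dodeca-2,3,5,9-tetraenoate
Conditions: Pd2(dba)3·CHCl3 (2.5 mol %), PPh3 (10 mol %), CO (10 bar), MeOH–THF, 25 °C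
Reagents that add atoms: carbon monoxide [C-]#[O+]
Why: Decarboxylative SN2' carbonylation of a propargylic carbonate: zerovalent palladium attacks C11 anti to the leaving group, CO inserts into the allenyl–palladium bond and the liberated methoxide closes the ester, so the S carbinol centre is translated into the aR allene axis.

Step 12
Reactants: 18 allenoate
Product: 20 (5R)-5-[(1E,4R,5E)-8-[(tert-butyldimethylsilyl)oxy]-4-hydroxy-2,6-dimethylocta-1,5-dien-1-yl]-3-(hydroxymethyl)-4-iodofuran-2(5H)-one, via bis-triethylsilyl iodobutenolide 19 (not isolated)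
Conditions: I2 (2.5 equiv), MeCN–H2O (15:1), 0 °C → rt; aq Na2S2O3/NaHCO3; then PPTS (0.2 equiv), MeOH, 0 °C
Reagents that add atoms: iodine II
Why: Iodolactonisation of a 2,3-allenoate: iodine activates C6=C7 and the ester carbonyl oxygen attacks C6 anti to it with loss of methanol, so the aR axis becomes 6R and C7 receives the iodide; mild acid then frees both triethylsilyl ethers while the primary TBS ether should stay.

Step 13
Reactants: 20 diol
Product: 21 {(5R)-5-[(1E,4R,5E)-4-acetoxy-8-[(tert-butyldimethylsilyl)oxy]-2,6-dimethylocta-1,5-dien-1-yl]-4-iodo-2-oxo-2,5-dihydrofuran-3-yl}methyl acetate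
Conditions: Ac2O, pyridine, DMAP (cat.), CH2Cl2, 0 °C
Reagents that add atoms: acetic anhydride CC(=O)OC(C)=O
Why: DMAP-catalysed acyl transfer esterifies the C13 and C2 hydroxyls in one operation and so installs both acetates of the target.

Step 14
Reactants: 21 diacetate
Product: 22 {(5R)-5-[(1E,4R,5E)-4-acetoxy-8-hydroxy-2,6-dimethylocta-1,5-dien-1-yl]-4-iodo-2-oxo-2,5-dihydrofuran-3-yl}methyl acetate
Conditions: HF·pyridine, pyridine, THF, 0 °C → rt
Reagents that add atoms: none
Why: Buffered fluoride cleaves the primary TBS ether (desilylation) without touching the acetates, the lactone or the alkenyl iodide.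

Step 15
Reactants: 22 primary alcohol
Product: 23 {(5R)-5-[(1E,4R,5E)-4-acetoxy-2,6-dimethyl-8-oxoocta-1,5-dien-1-yl]-4-iodo-2-oxo-2,5-dihydrofuran-3-yl}methyl acetate
Conditions: Dess–Martin periodinane (1.5 equiv), NaHCO3, CH2Cl2, 0 °C; used crude at once
Reagents that add atoms: none
Why: Buffered Dess–Martin oxidation gives the β,γ-unsaturated C8 aldehyde under neutral conditions that should not move the C1=C10 double bond into conjugation.

Step 16
Reactants: 23 iodobutenolide aldehyde
Product: 24 (2R,6R,8S)-2,13-diacetoxy-8-hydroxygermacra-1(10)E,4E,7(11)-trien-12,6-olide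
Conditions: CrCl2 (8 equiv), NiCl2 (0.1 equiv), degassed DMSO–THF (3:1), rt, 23 added over 10 h (final 2 mM)
Reagents that add atoms: none
Why: Zerovalent nickel (from NiCl2 and CrCl2) inserts into the activated C7–I bond of the β-iodobutenolide, the alkenylnickel transmetalates to trivalent chromium and the alkenylchromium adds to the tethered C8 aldehyde in an intramolecular Nozaki–Hiyama–Kishi reaction; the closest known cases are Nozaki–Hiyama–Kishi macrocyclisations to medium carbocycles and couplings of β-iodo-enoates with aldehydes. The ten-membered ring closes in a 10-exo-trig mode onto the carbonyl carbon, the butenolide ring being already in place. The new C8 centre is set under substrate control: 1,3-allylic strain with the C13 acetoxymethyl group keeps the aldehyde hydrogen in the butenolide plane, the C6 centre and the two E-olefins fix the path of the tether, and the chromium-bound oxygen is expected to take the outer, pseudo-equatorial 8α site, which is 8S. Chemoselectivity is needed against two acetates, the lactone and the enolisable β,γ-unsaturated aldehyde, and the neutral, non-basic alkenylchromium secures it. Ring closure must outrun oligomerisation and proto-deiodination, which slow addition into a dilute CrCl2 suspension and the pre-organised E,E-diene chain should favour.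

Step 17
Reactants: 24 macrocyclic alcohol
Product: 25 (2R,6R,8S)-2,13-diacetoxy-8-(methacryloyloxy)germacra-1(10)E,4E,7(11)-trien-12,6-olide (CNP0309304.1)
Conditions: methacrylic anhydride (3 equiv), DMAP (0.2 equiv), pyridine, CH2Cl2, 0 °C → rt
Reagents that add atoms: methacrylic anhydride C=C(C)C(=O)OC(=O)C(C)=C
Why: DMAP-catalysed acyl transfer esterifies the C8 hydroxyl with retention under weakly basic conditions that should not epimerise the γ-position of the butenolide.

Compound list
1 | tert-butyl(but-3-yn-1-yloxy)dimethylsilane | C#CCCO[Si](C)(C)C(C)(C)C | starting material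
2 | [(E)-4-[(tert-butyldimethylsilyl)oxy]-2-methylbut-1-en-1-yl]dimethylalane | C[Al](C)/C=C(\C)CCO[Si](C)(C)C(C)(C)C | intermediate
3 | lithium butyl[(E)-4-[(tert-butyldimethylsilyl)oxy]-2-methylbut-1-en-1-yl]dimethylalanate | [Li+].CCCC[Al-](C)(C)/C=C(\C)CCO[Si](C)(C)C(C)(C)C | intermediate
4 | (E)-5-[(tert-butyldimethylsilyl)oxy]-3-methylpent-2-en-1-ol | OC/C=C(\C)CCO[Si](C)(C)C(C)(C)C | intermediate
5 | (E)-5-[(tert-butyldimethylsilyl)oxy]-3-methylpent-2-enal | O=C/C=C(\C)CCO[Si](C)(C)C(C)(C)C | intermediate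
6 | ethyl 3-methylbut-2-enoate | CCOC(=O)C=C(C)C | starting material
7 | lithium 1-ethoxy-3-methylbuta-1,3-dien-1-olate | [Li+].CCOC([O-])=CC(C)=C | intermediate
8 | tert-butyl[(1-ethoxy-3-methylbuta-1,3-dien-1-yl)oxy]dimethylsilane (acetal geometry not defined) | CCOC(=CC(C)=C)O[Si](C)(C)C(C)(C)C | intermediate
9 | ethyl (2E,5R,6E)-9-[(tert-butyldimethylsilyl)oxy]-5-hydroxy-3,7-dimethylnona-2,6-dienoate | CCOC(=O)/C=C(\C)C[C@@H](O)/C=C(\C)CCO[Si](C)(C)C(C)(C)C | intermediate
10 | ethyl (2E,5R,6E)-9-[(tert-butyldimethylsilyl)oxy]-3,7-dimethyl-5-[(triethylsilyl)oxy]nona-2,6-dienoate | CCOC(=O)/C=C(\C)C[C@@H](O[Si](CC)(CC)CC)/C=C(\C)CCO[Si](C)(C)C(C)(C)C | intermediate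
11 | (2E,5R,6E)-9-[(tert-butyldimethylsilyl)oxy]-3,7-dimethyl-5-[(triethylsilyl)oxy]nona-2,6-dien-1-ol | OC/C=C(\C)C[C@@H](O[Si](CC)(CC)CC)/C=C(\C)CCO[Si](C)(C)C(C)(C)C | intermediate
12 | (2E,5R,6E)-9-[(tert-butyldimethylsilyl)oxy]-3,7-dimethyl-5-[(triethylsilyl)oxy]nona-2,6-dienal | O=C/C=C(\C)C[C@@H](O[Si](CC)(CC)CC)/C=C(\C)CCO[Si](C)(C)C(C)(C)C | intermediate
13 | prop-2-yn-1-ol | C#CCO | starting material
14 | triethyl(prop-2-yn-1-yloxy)silane | C#CCO[Si](CC)(CC)CC | intermediate
15 | methyl{3-[(triethylsilyl)oxy]prop-1-yn-1-yl}zinc | C[Zn]C#CCO[Si](CC)(CC)CC | intermediate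
16 | (4S,5E,8R,9E)-12-[(tert-butyldimethylsilyl)oxy]-6,10-dimethyl-1,8-bis[(triethylsilyl)oxy]dodeca-5,9-dien-2-yn-4-ol | CC[Si](CC)(CC)OCC#C[C@@H](O)/C=C(\C)C[C@@H](O[Si](CC)(CC)CC)/C=C(\C)CCO[Si](C)(C)C(C)(C)C | intermediate
17 | (4S,5E,8R,9E)-12-[(tert-butyldimethylsilyl)oxy]-6,10-dimethyl-1,8-bis[(triethylsilyl)oxy]dodeca-5,9-dien-2-yn-4-yl methyl carbonate | CC[Si](CC)(CC)OCC#C[C@@H](OC(=O)OC)/C=C(\C)C[C@@H](O[Si](CC)(CC)CC)/C=C(\C)CCO[Si](C)(C)C(C)(C)C | intermediate
18 | methyl (aR,5E,8R,9E)-12-[(tert-butyldimethylsilyl)oxy]-6,10-dimethyl-8-[(triethylsilyl)oxy]-2-{[(triethylsilyl)oxy]methyl}dodeca-2,3,5,9-tetraenoate | COC(=O)C(CO[Si](CC)(CC)CC)=[C@]=C([H])/C=C(\C)C[C@@H](O[Si](CC)(CC)CC)/C=C(\C)CCO[Si](C)(C)C(C)(C)C | intermediate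
19 | (5R)-5-[(1E,4R,5E)-8-[(tert-butyldimethylsilyl)oxy]-2,6-dimethyl-4-[(triethylsilyl)oxy]octa-1,5-dien-1-yl]-4-iodo-3-{[(triethylsilyl)oxy]methyl}furan-2(5H)-one | CC[Si](CC)(CC)OCC1=C(I)[C@@H](/C=C(\C)C[C@@H](O[Si](CC)(CC)CC)/C=C(\C)CCO[Si](C)(C)C(C)(C)C)OC1=O | intermediate
20 | (5R)-5-[(1E,4R,5E)-8-[(tert-butyldimethylsilyl)oxy]-4-hydroxy-2,6-dimethylocta-1,5-dien-1-yl]-3-(hydroxymethyl)-4-iodofuran-2(5H)-one | OCC1=C(I)[C@@H](/C=C(\C)C[C@@H](O)/C=C(\C)CCO[Si](C)(C)C(C)(C)C)OC1=O | intermediate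
21 | {(5R)-5-[(1E,4R,5E)-4-acetoxy-8-[(tert-butyldimethylsilyl)oxy]-2,6-dimethylocta-1,5-dien-1-yl]-4-iodo-2-oxo-2,5-dihydrofuran-3-yl}methyl acetate | CC(=O)OCC1=C(I)[C@@H](/C=C(\C)C[C@@H](OC(C)=O)/C=C(\C)CCO[Si](C)(C)C(C)(C)C)OC1=O | intermediate
22 | {(5R)-5-[(1E,4R,5E)-4-acetoxy-8-hydroxy-2,6-dimethylocta-1,5-dien-1-yl]-4-iodo-2-oxo-2,5-dihydrofuran-3-yl}methyl acetate | CC(=O)OCC1=C(I)[C@@H](/C=C(\C)C[C@@H](OC(C)=O)/C=C(\C)CCO)OC1=O | intermediate
23 | {(5R)-5-[(1E,4R,5E)-4-acetoxy-2,6-dimethyl-8-oxoocta-1,5-dien-1-yl]-4-iodo-2-oxo-2,5-dihydrofuran-3-yl}methyl acetate | CC(=O)OCC1=C(I)[C@@H](/C=C(\C)C[C@@H](OC(C)=O)/C=C(\C)CC=O)OC1=O | intermediate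
24 | (2R,6R,8S)-2,13-diacetoxy-8-hydroxygermacra-1(10)E,4E,7(11)-trien-12,6-olide | O[C@H]1C/C(C)=C/[C@H](OC(C)=O)C/C(C)=C/[C@H]2OC(=O)C(COC(C)=O)=C12 | intermediate
25 | (2R,6R,8S)-2,13-diacetoxy-8-(methacryloyloxy)germacra-1(10)E,4E,7(11)-trien-12,6-olide | C=C(C)C(=O)O[C@H]1C/C(C)=C/[C@H](OC(C)=O)C/C(C)=C/[C@H]2OC(=O)C(COC(C)=O)=C12 | target

Total step count: 17. Longest linear sequence: 15 steps (steps 1, 2, 4–7 and 9–17, from compound 1); steps 3 and 8 make the two side components.

Steps most likely to fail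

Step 16 (key step). The aldehyde may be attacked on the wrong face, with the chromium-bound oxygen on the inner side of the forming ring, so that the 8R epimer dominates; transannular strain may also slow ring closure. The fallback sets out from 23 and comes back at 25. The same ring closure then gives (2R,6R,8R)-2,13-diacetoxy-8-hydroxygermacra-1(10)E,4E,7(11)-trien-12,6-olide F1. Instead of acylation with retention, this alcohol is esterified under Mitsunobu conditions (methacrylic acid, PPh3, DIAD, THF, 0 °C). The SN2 inversion at C8 installs the methacrylate and gives 25 directly. Either epimer can therefore be carried to the target, 24 by step 17 and its epimer by inversion.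

Step 11. The carbonate may ionise in the allylic rather than the propargylic sense, or the allenylpalladium may racemise before CO insertion, so regiocontrol or the centre-to-axis transfer is lost. The fallback sets out from 12, comes back at 20, and keeps the C6–O bond made in the alkynylation. Enal 12 is alkynylated with methyl propiolate under the same zinc catalysis with the antipodal ligand (Si-face attack) to give methyl (4R,5E,8R,9E)-12-[(tert-butyldimethylsilyl)oxy]-4-hydroxy-6,10-dimethyl-8-[(triethylsilyl)oxy]dodeca-5,9-dien-2-ynoate F2. A MgI2-promoted iodo-aldol (β-iodo Morita–Baylis–Hillman) reaction with formaldehyde in CH2Cl2 puts iodide on C7 and the hydroxymethyl group on C11. The isomer with the C6 hydroxyl cis to the ester lactonises, and the other should equilibrate by iodide addition–elimination. The product is (5R)-5-[(1E,4R,5E)-8-[(tert-butyldimethylsilyl)oxy]-2,6-dimethyl-4-[(triethylsilyl)oxy]octa-1,5-dien-1-yl]-3-(hydroxymethyl)-4-iodofuran-2(5H)-one F3. PPTS in methanol then removes the triethylsilyl ether to give 20. No allene and no palladium are involved, and C6 keeps the configuration set by the ligand.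

Step 12. The axis-to-centre transfer may erode through an open, vinyl-stabilised cation at C6, and the trisubstituted olefins may be iodinated in competition. The fallback sets out from 18 and comes back at 24. A copper-mediated bromolactonisation (CuBr2, acetone–H2O, 65 °C) is an inner-sphere halolactonisation without a free halonium ion, and the acid it sets free removes the triethylsilyl groups. It gives (5R)-4-bromo-5-[(1E,4R,5E)-8-[(tert-butyldimethylsilyl)oxy]-4-hydroxy-2,6-dimethylocta-1,5-dien-1-yl]-3-(hydroxymethyl)furan-2(5H)-one F4. Acetylation as in step 13 gives {(5R)-5-[(1E,4R,5E)-4-acetoxy-8-[(tert-butyldimethylsilyl)oxy]-2,6-dimethylocta-1,5-dien-1-yl]-4-bromo-2-oxo-2,5-dihydrofuran-3-yl}methyl acetate F5. Desilylation as in step 14 gives {(5R)-5-[(1E,4R,5E)-4-acetoxy-8-hydroxy-2,6-dimethylocta-1,5-dien-1-yl]-4-bromo-2-oxo-2,5-dihydrofuran-3-yl}methyl acetate F6. Oxidation as in step 15 gives {(5R)-5-[(1E,4R,5E)-4-acetoxy-2,6-dimethyl-8-oxoocta-1,5-dien-1-yl]-4-bromo-2-oxo-2,5-dihydrofuran-3-yl}methyl acetate F7. Its activated alkenyl bromide enters the same CrCl2/NiCl2 ring closure to give 24.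

Further compounds
F1 | step 16 | (2R,6R,8R)-2,13-diacetoxy-8-hydroxygermacra-1(10)E,4E,7(11)-trien-12,6-olide | O[C@@H]1C/C(C)=C/[C@H](OC(C)=O)C/C(C)=C/[C@H]2OC(=O)C(COC(C)=O)=C12
F2 | step 11 | methyl (4R,5E,8R,9E)-12-[(tert-butyldimethylsilyl)oxy]-4-hydroxy-6,10-dimethyl-8-[(triethylsilyl)oxy]dodeca-5,9-dien-2-ynoate | COC(=O)C#C[C@H](O)/C=C(\C)C[C@@H](O[Si](CC)(CC)CC)/C=C(\C)CCO[Si](C)(C)C(C)(C)C
F3 | step 11 | (5R)-5-[(1E,4R,5E)-8-[(tert-butyldimethylsilyl)oxy]-2,6-dimethyl-4-[(triethylsilyl)oxy]octa-1,5-dien-1-yl]-3-(hydroxymethyl)-4-iodofuran-2(5H)-one | OCC1=C(I)[C@@H](/C=C(\C)C[C@@H](O[Si](CC)(CC)CC)/C=C(\C)CCO[Si](C)(C)C(C)(C)C)OC1=O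
F4 | step 12 | (5R)-4-bromo-5-[(1E,4R,5E)-8-[(tert-butyldimethylsilyl)oxy]-4-hydroxy-2,6-dimethylocta-1,5-dien-1-yl]-3-(hydroxymethyl)furan-2(5H)-one | OCC1=C(Br)[C@@H](/C=C(\C)C[C@@H](O)/C=C(\C)CCO[Si](C)(C)C(C)(C)C)OC1=O
F5 | step 12 | {(5R)-5-[(1E,4R,5E)-4-acetoxy-8-[(tert-butyldimethylsilyl)oxy]-2,6-dimethylocta-1,5-dien-1-yl]-4-bromo-2-oxo-2,5-dihydrofuran-3-yl}methyl acetate | CC(=O)OCC1=C(Br)[C@@H](/C=C(\C)C[C@@H](OC(C)=O)/C=C(\C)CCO[Si](C)(C)C(C)(C)C)OC1=O
F6 | step 12 | {(5R)-5-[(1E,4R,5E)-4-acetoxy-8-hydroxy-2,6-dimethylocta-1,5-dien-1-yl]-4-bromo-2-oxo-2,5-dihydrofuran-3-yl}methyl acetate | CC(=O)OCC1=C(Br)[C@@H](/C=C(\C)C[C@@H](OC(C)=O)/C=C(\C)CCO)OC1=O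
F7 | step 12 | {(5R)-5-[(1E,4R,5E)-4-acetoxy-2,6-dimethyl-8-oxoocta-1,5-dien-1-yl]-4-bromo-2-oxo-2,5-dihydrofuran-3-yl}methyl acetate | CC(=O)OCC1=C(Br)[C@@H](/C=C(\C)C[C@@H](OC(C)=O)/C=C(\C)CC=O)OC1=O
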